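The plan forms the benzene ring (ring A) last, by disconnecting C5–C6 back to a four-membered ring derived from a squarate ester. Ring A carries hydroxyls at C5 and C8 in a 1,4 relationship, with C4a (bearing C4) and C8a (bearing O1) between them; a 4-hydroxy-4-vinylcyclobutenone carrying an alkyl and an alkoxy group on its double bond unfolds into exactly this pattern on heating. Precursor 23 is therefore a dihydropyran-fused cyclobutenone in which O1, the (R)-C2 centre (from (R)-epichlorohydrin) and a dithiane-masked C4 are already in place. One thermal operation opens the small ring, closes ring A and aromatises it; dithioketal hydrolysis then releases the C4 ketone.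

Key step: step 7

Remark: chroman numbering (O1, C2, C3, C4, C4a, C5 to C8, C8a) is used for the corresponding atoms of every intermediate; 2-(tert-butyldimethylsilyl)-1,3-dithiane, (R)-epichlorohydrin and vinylmagnesium bromide (THF solution) are taken to be purchased.

Step 1
Reactants: 1 1-hexyne; 2 1,10-dibromodecane
Product: 4 16-bromohexadec-5-yne, via hex-1-ynyllithium 3 (not isolated)
Conditions: n-BuLi, THF, −78 → 0 °C; then 2 (3 equiv), DMPU, 0 °C → rt
Reagents that add atoms: none
Why: SN2 alkylation of a lithium acetylide by a primary alkyl bromide, accelerated by the dipolar cosolvent; the excess of dibromide should hold back double alkylation and can be recovered by distillation.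

Step 2
Reactants: 4 16-bromohexadec-5-yne
Product: 5 (5Z)-16-bromohexadec-5-ene
Conditions: H2 (1 atm), Pd/CaCO3 poisoned with Pb(OAc)2 (Lindlar catalyst), quinoline, hexane, rt
Reagents that add atoms: none
Why: Lindlar semi-hydrogenation, in which syn delivery of hydrogen on the lead-poisoned palladium surface should stop at the Z alkene while the primary bromide stays inert.

Step 3
Reactants: 5 (5Z)-16-bromohexadec-5-ene; 6 (R)-epichlorohydrin
Product: 10 (2R)-2-[(12Z)-heptadec-12-en-1-yl]oxirane, via Grignard reagent 7 (not isolated), via magnesium alkoxide 8 (not isolated), via chlorohydrin 9 (not isolated)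
Conditions: Mg, THF, 40 °C; then 6, CuI (10 mol %), THF, −40 → −20 °C; 1 M HCl quench; crude 9, NaOH, THF/MeOH, 0 °C → rt
Reagents that add atoms: none
Why: Copper-catalysed Grignard opening of the oxirane at its CH2 terminus (faster at low temperature than chloride displacement) followed by base-induced intramolecular Williamson closure of the chlorohydrin; the C–O bond at the stereocentre is never broken, so (R)-6 should give (R)-10.

Step 4
Reactants: 10 (2R)-2-[(12Z)-heptadec-12-en-1-yl]oxirane; 11 2-(tert-butyldimethylsilyl)-1,3-dithiane; 12 diisopropyl squarate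
Product: 18 3-{2-[(2R,14Z)-2-(tert-butyldimethylsilyloxy)nonadec-14-en-1-yl]-1,3-dithian-2-yl}-4-isopropoxycyclobut-3-ene-1,2-dione, via lithiated silyldithiane 13 (not isolated), via lithium alkoxide 14 (not isolated), via relay anion 15 (not isolated), via squarate adduct 16 (not isolated), via trifluoroacetate 17 (not isolated)
Conditions: 11 (1.1 equiv), t-BuLi, Et2O, −78 → −45 °C; 10, Et2O, −78 → −25 °C; HMPA, THF, −78 → −40 °C; cannulated into 12 (1.3 equiv), THF, −78 °C; (CF3CO)2O (2 equiv), −78 → 0 °C; H2O, 0 °C → rt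
Reagents that add atoms: water, O
Why: Anion relay linchpin coupling in which the silyl-stabilised dithiane anion opens the terminal oxirane at CH2, HMPA then triggers a 1,4-Brook rearrangement (silyl shift from carbon to oxygen) that protects the alkoxide and moves the charge to the dithiane carbon, and this anion adds 1,2 to a squarate carbonyl, after which acylation, ionisation to the alkoxy-stabilised cyclobutenyl cation and hydrolytic loss of propan-2-ol give the cyclobutenedione (a competing conjugate addition–elimination would lead to the same product); the C2–O bond is untouched, so C2 stays R.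

Step 5
Reactants: 18 3-{2-[(2R,14Z)-2-(tert-butyldimethylsilyloxy)nonadec-14-en-1-yl]-1,3-dithian-2-yl}-4-isopropoxycyclobut-3-ene-1,2-dione
Product: 20 (3R)-3-[(12Z)-heptadec-12-en-1-yl]spiro[2-oxabicyclo[4.2.0]oct-1(6)-ene-5,2'-[1,3]dithiane]-7,8-dione, via hydroxy dione 19 (not isolated)
Conditions: HF·pyridine, pyridine, THF, 0 °C → rt; then Et3N, CH2Cl2, rt
Reagents that add atoms: none
Why: Buffered fluoride cleaves the secondary silyl ether and the freed hydroxyl displaces isopropoxide from the vinylogous ester carbon (future C8a) by intramolecular addition–elimination, a six-membered closure assisted by the quaternary dithiane carbon; the C2–O bond is retained, so C2 stays R.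

Step 6
Reactants: 20 (3R)-3-[(12Z)-heptadec-12-en-1-yl]spiro[2-oxabicyclo[4.2.0]oct-1(6)-ene-5,2'-[1,3]dithiane]-7,8-dione; 21 vinylmagnesium bromide
Product: 23 (3R)-3-[(12Z)-heptadec-12-en-1-yl]-8-hydroxy-8-vinylspiro[2-oxabicyclo[4.2.0]oct-1(6)-ene-5,2'-[1,3]dithiane]-7-one (both carbinol epimers), via magnesium alkoxide 22 (not isolated)
Conditions: 21 (1.2 equiv), THF, −78 °C; aq NH4Cl at −78 °C
Reagents that add atoms: none
Why: Grignard 1,2-addition should take place at the more ketone-like carbonyl next to C8a, the other carbonyl being a vinylogous ester flanked by the dithiane; the carbinol centre is formed without control, which is harmless because step 7 destroys it, and the cold quench avoids alkoxide-accelerated ring opening.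

Step 7
Reactants: 23 (3R)-3-[(12Z)-heptadec-12-en-1-yl]-8-hydroxy-8-vinylspiro[2-oxabicyclo[4.2.0]oct-1(6)-ene-5,2'-[1,3]dithiane]-7-one
Product: 26 (2R)-2-[(12Z)-heptadec-12-en-1-yl]spiro[chromane-4,2'-[1,3]dithiane]-5,8-diol, via dienylketene 24 (not isolated), via cyclohexadienone 25 (not isolated)
Conditions: degassed toluene (0.01 M), 110 °C, argon
Reagents that add atoms: none
Why: Heat should break the C5–C8 σ-bond of the cyclobutenone in a conrotatory 4π electrocyclic opening to dienylketene 24, whose ketene carbon (C5) then bonds to the vinyl terminus (C6) to give cyclohexadienone 25, and enolisation of that dienone delivers the aromatic 5,8-diol. The closest known reaction type is the Moore rearrangement of squarate-derived 4-alkenyl-4-hydroxycyclobutenones to hydroquinones, used here on a ring-fused member of that class. Ring A closes by thermal disrotatory 6π electrocyclisation, helped by the fact that the ketene and enol double bonds are exocyclic on the neighbouring pyran atoms C4a and C8a and are thus locked s-cis. No stereocentre is formed, since the carbinol carbon becomes aromatic C8 (so both epimers of 23 converge) and C2 is a spectator. The step needs outward rotation of the hydroxyl so that the vinyl group turns inward next to the ketene, which the donor character of the hydroxyl ensures under thermal conditions, and no regiochemical issue exists because C6 and C7 carry only hydrogen. High dilution and exclusion of oxygen guard the ketene against intermolecular capture and the hydroquinone against oxidation, and 26 is used at once.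

Step 8
Reactants: 26 (2R)-2-[(12Z)-heptadec-12-en-1-yl]spiro[chromane-4,2'-[1,3]dithiane]-5,8-diol
Product: 27 (2R)-2-[(12Z)-heptadec-12-en-1-yl]-5,8-dihydroxy-2,3-dihydro-4H-chromen-4-one
Conditions: MeI (excess), CaCO3, MeCN/H2O (9:1), 40 °C, argon; aq Na2S2O4 wash
Reagents that add atoms: water, O
Why: Alkylative dithioketal hydrolysis, in which S-methylation turns the sulfurs into leaving groups and water captures the ring-stabilised thionium ion to give the C4 ketone; the near-neutral CaCO3 buffer should avoid base-induced opening of the chromanone that would erode C2, and dithionite returns any quinone formed by stray oxidation to the hydroquinone.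

Compound list
1 | 1-hexyne | CCCCC#C | starting material
2 | 1,10-dibromodecane | BrCCCCCCCCCCBr | starting material
3 | hex-1-yn-1-yllithium | CCCCC#C[Li] | intermediate
4 | 16-bromohexadec-5-yne | CCCCC#CCCCCCCCCCCBr | intermediate
5 | (5Z)-16-bromohexadec-5-ene | CCCC/C=C\CCCCCCCCCCBr | intermediate
6 | (R)-epichlorohydrin [(2R)-2-(chloromethyl)oxirane] | ClC[C@H]1CO1 | starting material
7 | (11Z)-hexadec-11-en-1-ylmagnesium bromide | CCCC/C=C\CCCCCCCCCC[Mg]Br | intermediate
8 | bromomagnesium (2R,14Z)-1-chlorononadec-14-en-2-olate | CCCC/C=C\CCCCCCCCCCC[C@@H](O[Mg]Br)CCl | intermediate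
9 | (2R,14Z)-1-chlorononadec-14-en-2-ol | CCCC/C=C\CCCCCCCCCCC[C@@H](O)CCl | intermediate
10 | (2R)-2-[(12Z)-heptadec-12-en-1-yl]oxirane | CCCC/C=C\CCCCCCCCCCC[C@@H]1CO1 | intermediate
11 | 2-(tert-butyldimethylsilyl)-1,3-dithiane | CC(C)(C)[Si](C)(C)C1SCCCS1 | starting material
12 | diisopropyl squarate (3,4-diisopropoxycyclobut-3-ene-1,2-dione) | CC(C)OC1=C(OC(C)C)C(=O)C1=O | starting material
13 | 2-lithio-2-(tert-butyldimethylsilyl)-1,3-dithiane | CC(C)(C)[Si](C)(C)C1([Li])SCCCS1 | intermediate
14 | lithium (2R,14Z)-1-[2-(tert-butyldimethylsilyl)-1,3-dithian-2-yl]nonadec-14-en-2-olate | CCCC/C=C\CCCCCCCCCCC[C@@H](O[Li])CC1([Si](C)(C)C(C)(C)C)SCCCS1 | intermediate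
15 | {2-[(2R,14Z)-2-(tert-butyldimethylsilyloxy)nonadec-14-en-1-yl]-1,3-dithian-2-yl}lithium | CCCC/C=C\CCCCCCCCCCC[C@@H](O[Si](C)(C)C(C)(C)C)CC1([Li])SCCCS1 | intermediate
16 | lithium 1-{2-[(2R,14Z)-2-(tert-butyldimethylsilyloxy)nonadec-14-en-1-yl]-1,3-dithian-2-yl}-2,3-diisopropoxy-4-oxocyclobut-2-en-1-olate (either carbinol epimer) | CCCC/C=C\CCCCCCCCCCC[C@@H](O[Si](C)(C)C(C)(C)C)CC1(SCCCS1)C2(O[Li])C(OC(C)C)=C(OC(C)C)C2=O | intermediate
17 | 1-{2-[(2R,14Z)-2-(tert-butyldimethylsilyloxy)nonadec-14-en-1-yl]-1,3-dithian-2-yl}-2,3-diisopropoxy-4-oxocyclobut-2-en-1-yl trifluoroacetate | CCCC/C=C\CCCCCCCCCCC[C@@H](O[Si](C)(C)C(C)(C)C)CC1(SCCCS1)C2(OC(=O)C(F)(F)F)C(OC(C)C)=C(OC(C)C)C2=O | intermediate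
18 | 3-{2-[(2R,14Z)-2-(tert-butyldimethylsilyloxy)nonadec-14-en-1-yl]-1,3-dithian-2-yl}-4-isopropoxycyclobut-3-ene-1,2-dione | CCCC/C=C\CCCCCCCCCCC[C@@H](O[Si](C)(C)C(C)(C)C)CC1(SCCCS1)C2=C(OC(C)C)C(=O)C2=O | intermediate
19 | 3-{2-[(2R,14Z)-2-hydroxynonadec-14-en-1-yl]-1,3-dithian-2-yl}-4-isopropoxycyclobut-3-ene-1,2-dione | CCCC/C=C\CCCCCCCCCCC[C@@H](O)CC1(SCCCS1)C2=C(OC(C)C)C(=O)C2=O | intermediate
20 | (3R)-3-[(12Z)-heptadec-12-en-1-yl]spiro[2-oxabicyclo[4.2.0]oct-1(6)-ene-5,2'-[1,3]dithiane]-7,8-dione (pyran-fused cyclobutenedione; O1, C2 to C4, C4a, C8a in place) | CCCC/C=C\CCCCCCCCCCC[C@@H]1CC2(SCCCS2)C3=C(O1)C(=O)C3=O | intermediate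
21 | vinylmagnesium bromide | C=C[Mg]Br | starting material
22 | bromomagnesium alkoxide of 23 (both carbinol epimers) | CCCC/C=C\CCCCCCCCCCC[C@@H]1CC2(SCCCS2)C3=C(O1)C(O[Mg]Br)(C=C)C3=O | intermediate
23 | (3R)-3-[(12Z)-heptadec-12-en-1-yl]-8-hydroxy-8-vinylspiro[2-oxabicyclo[4.2.0]oct-1(6)-ene-5,2'-[1,3]dithiane]-7-one (pyran-fused 4-hydroxy-4-vinylcyclobutenone, both carbinol epimers) | CCCC/C=C\CCCCCCCCCCC[C@@H]1CC2(SCCCS2)C3=C(O1)C(O)(C=C)C3=O | intermediate
24 | dienylketene: (R)-dihydropyran with the C4 dithioketal, an exocyclic ketene on C4a and an exocyclic (Z)-enol C8a=C8(OH)–CH=CH2 whose vinyl group lies cis to C4a | CCCC/C=C\CCCCCCCCCCC[C@@H]1CC2(SCCCS2)C(=C=O)/C(O1)=C(/O)C=C | intermediate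
25 | (2R)-2-[(12Z)-heptadec-12-en-1-yl]-8-hydroxy-2,3-dihydrospiro[chromene-4,2'-[1,3]dithian]-5(6H)-one (cyclohexa-2,4-dienone tautomer) | CCCC/C=C\CCCCCCCCCCC[C@@H]1CC2(SCCCS2)C3=C(O1)C(O)=CCC3=O | intermediate
26 | (2R)-2-[(12Z)-heptadec-12-en-1-yl]spiro[chromane-4,2'-[1,3]dithiane]-5,8-diol | CCCC/C=C\CCCCCCCCCCC[C@@H]1CC2(SCCCS2)c3c(O)ccc(O)c3O1 | intermediate
27 | (2R)-2-[(12Z)-heptadec-12-en-1-yl]-5,8-dihydroxy-2,3-dihydro-4H-chromen-4-one (CNP0081592.1) | CCCC/C=C\CCCCCCCCCCC[C@@H]1CC(=O)c2c(O)ccc(O)c2O1 | target

Total step count: 8. Longest linear sequence: 8 steps (1 to 27; compounds 2, 6, 11, 12 and 21 enter as purchased partners).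

Steps most likely to fail

Step 7. At the reaction temperature the free tertiary hydroxyl of one molecule may add to the ketene of another before ring closure, and the electron-rich hydroquinone may be oxidised by traces of air during heating or work-up. The fallback sets out from 23 and runs the ring expansion on a capped carbinol. Silylation with N-(trimethylsilyl)imidazole in CH2Cl2 at 0 °C should give the carbinol trimethylsilyl ether (3R)-3-[(12Z)-heptadec-12-en-1-yl]-8-(trimethylsilyloxy)-8-vinylspiro[2-oxabicyclo[4.2.0]oct-1(6)-ene-5,2'-[1,3]dithiane]-7-one F1. Its thermolysis in degassed toluene should follow the same opening and closure and deliver the 8-O-trimethylsilyl hydroquinone dithioketal F2, which has no free carbinol to attack a ketene and is much harder to oxidise. Cleavage of the aryl silyl ether with HF·pyridine in THF at 0 °C under argon, immediately before step 8, rejoins the route at 26.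

Step 4. The silyl shift may be incomplete, or the three components may be out of balance when the squarate is met, so that leftover 13, unrearranged 14 or an excess of 15 consumes the squarate or attacks the newly formed dione. The fallback sets out from oxirane 10 and builds the nucleophile in separate operations.
- 2-Lithio-1,3-dithiane F3, made from 1,3-dithiane and n-BuLi in THF at −30 °C, should open 10 at CH2 to give lithium (2R,14Z)-1-(1,3-dithian-2-yl)nonadec-14-en-2-olate F4.
- Aqueous NH4Cl converts this into (2R,14Z)-1-(1,3-dithian-2-yl)nonadec-14-en-2-ol F5.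
- TBSCl and imidazole in DMF should then give the silyl ether tert-butyl{[(2R,14Z)-1-(1,3-dithian-2-yl)nonadec-14-en-2-yl]oxy}dimethylsilane F6, which is purified.
- Metalation of a weighed amount with t-BuLi in THF/HMPA at −78 °C gives anion 15. The HMPA also disfavours the reverse silyl shift from oxygen to carbon.
- Anion 15 is added slowly to squarate 12 and treated with (CF3CO)2O and water as in step 4, so that the route is rejoined at 18.

Step 8. S-Methylation of the hindered dithioketal may be slow. Long exposure then invites O-methylation of the phenols, oxidation of the hydroquinone, or base-assisted opening of the chromanone with loss of configuration at C2. The fallback sets out from 26 and unmasks oxidatively on purpose. PhI(OCOCF3)2 (about 3 equiv) in MeCN/H2O at 0 °C should oxidise the hydroquinone and cleave the dithioketal within minutes, giving (2R)-2-[(12Z)-heptadec-12-en-1-yl]-2,3-dihydro-4H-chromene-4,5,8-trione F7. After extraction only, aqueous Na2S2O4 with EtOAc should reduce the quinone, and the route is rejoined at 27.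

Further compounds
F1 | step 7 | (3R)-3-[(12Z)-heptadec-12-en-1-yl]-8-(trimethylsilyloxy)-8-vinylspiro[2-oxabicyclo[4.2.0]oct-1(6)-ene-5,2'-[1,3]dithiane]-7-one | CCCC/C=C\CCCCCCCCCCC[C@@H]1CC2(SCCCS2)C3=C(O1)C(O[Si](C)(C)C)(C=C)C3=O
F2 | step 7 | (2R)-2-[(12Z)-heptadec-12-en-1-yl]-8-(trimethylsilyloxy)spiro[chromane-4,2'-[1,3]dithian]-5-ol | CCCC/C=C\CCCCCCCCCCC[C@@H]1CC2(SCCCS2)c3c(O)ccc(O[Si](C)(C)C)c3O1
F3 | step 4 | 2-lithio-1,3-dithiane | [Li]C1SCCCS1
F4 | step 4 | lithium (2R,14Z)-1-(1,3-dithian-2-yl)nonadec-14-en-2-olate | CCCC/C=C\CCCCCCCCCCC[C@@H](O[Li])CC1SCCCS1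
F5 | step 4 | (2R,14Z)-1-(1,3-dithian-2-yl)nonadec-14-en-2-ol | CCCC/C=C\CCCCCCCCCCC[C@@H](O)CC1SCCCS1
F6 | step 4 | tert-butyl{[(2R,14Z)-1-(1,3-dithian-2-yl)nonadec-14-en-2-yl]oxy}dimethylsilane | CCCC/C=C\CCCCCCCCCCC[C@@H](O[Si](C)(C)C(C)(C)C)CC1SCCCS1
F7 | step 8 | (2R)-2-[(12Z)-heptadec-12-en-1-yl]-2,3-dihydro-4H-chromene-4,5,8-trione | CCCC/C=C\CCCCCCCCCCC[C@@H]1CC(=O)C2=C(O1)C(=O)C=CC2=O
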